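## Structural features

The target is a labdane whose trans-fused decalin (rings A and B) carries two oxidised one-carbon arms on the same face: C19, a carboxyl carbon on quaternary C4 beside the C18 methyl, and C20, an acetoxymethyl group on quaternary C10. C19 is closed as a γ-lactone onto the axial β-oxygen at C6, so C4, C5 and C6 sit in a cis-fused oxolanone. Ring B continues with C8 (equatorial α-methyl, β-hydrogen) and the fully substituted C9, whose α-oxygen and β-C11 make it the spiro atom of an oxolane (O, C9, C11, C12, C13). C13 is a second spiro atom, shared with a 2,3-dihydrofuran (C13, C14=C15, O, C16). Six stereocentres are contiguous (C6–C5–C4 and C5–C10–C9–C8); the seventh, C13 (R), is insulated by C11 and C12 and differs from its epimer only by exchange of C14 and C16. Fragile groups are the cyclic enol ether with its allylic tertiary ether at C13 (acid opens it to a 3-alkylfuran and a 9-hydroxyl), the lactone (hydride, hydroxide) and the primary acetate (alkoxide; a free C20 hydroxyl could also attack C19). The difficulty lies in the two quaternary carbons with oxidised substituents, the oxygenated C9 next to C10 with a defined C8 methyl, and control of the remote C13. The key step uses the C4/C5/C6/C10 pattern: an axial ester-level carbon on C4, an oxygenated angular carbon on C10 and oxygen on C6 beside the C5–H are what the C4 radical of an α-methyl β-keto ester leaves when it closes rings A and B onto a C6-oxygenated diene; the C3 carbonyl is deleted afterwards.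

## Logic of the disconnections

53 is taken back through 52 and 50 to 49. No skeletal bond is cut; the C14=C15 enol ether is exchanged for a C14 ketone and then a C14 alcohol. The reason is that the enol ether is the acid-labile function and should appear last, under basic reductive conditions. The gain is a saturated, robust bis-ether for all earlier work. The demand is that enolisation of 50 can go only toward C15 and that the reduction of 52 spares lactone and acetate.

49 is opened at O16–C15 and O9–C13, which leads through 47 and 46 to 45. Cutting here lets C13 be set by a reagent-controlled epoxide that the 9-hydroxyl opens with inversion, instead of by the weak bias of the distant decalin. The gain is an acyclic allylic diol side chain. The demand is 5-exo opening at the tertiary epoxide carbon and ring closure between the two primary oxygens only.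

45 is cut at C12–C13 into 37 and 41; 41 comes from 38 through 40. This sp3–sp2 bond joins the complete decalin lactone to a four-carbon unit that already holds C13–C16 at the right oxidation levels. The gain is convergence. The demand is a coupling that keeps the alkene geometry (C12 cis to C15) and tolerates lactone, acetate and a tertiary alcohol.

37 is reopened at the lactone O–C6 bond and at C12–I to give 35 through 36. The C6 oxygen of 35 is equatorial, as the key step delivers it, so the lactone must form with inversion. The gain is that one activation serves both C6 and C12. The demand is backside attack at C6 by the axial C19 carbonyl and no reaction at the tertiary 9-hydroxyl.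

35 is traced through 34 and 33 to 32, 29 and 28; the C8–H bond, the C8=C17 bond and the C9–O bond are removed in turn. C9 is oxygenated through the C8 ketone because that is the only handle next to it. The gain is a simple ketone. The demands are enolisation toward C9, α-face oxidation, and delivery of the C8 hydrogen from the β face.

28 goes back to 27 and, by restoring the C3 carbonyl through 26 and 25, to 24. The C8 methylene is the source of the ketone and the C3 oxygen is a relic of the ring-forming step. The gain is that 24 is the direct product of that step. The demand is a deoxygenation that leaves the alkene and the esters alone.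

24 is cut at C4–C5 and C9–C10 to give 23. This removes both rings and four stereocentres and leaves an acyclic chain with one carbinol centre. The demand is a cyclization that starts at C4, closes two six-membered rings in the endo mode and ends by elimination, with the C6 substituent steering the facial sense.

23 is stripped of the acetyl group (22) and cut at C10–C20 (21) and at C1–C2 into 18 and 19. The two carbon arms on C10 are added at different times so that their positions relative to C6 are never in doubt. The gain is a commercial keto ester and an allylic bromide. The demand is γ-alkylation of a dianion in the presence of a vinyl iodide and a geometry-retaining hydroxymethylation.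

18 is traced through 17 and 16 to 15 and, by removing iodine and the C5 hydrogen, to 13. An alkyne is the simplest precursor of the trisubstituted alkene. The demand is a trans-hydrometalation directed by the C6 hydroxyl, which puts the metal, and later C20, cis to C6.

13 is taken to 12 and 11 and cut at C5–C6 into 8 and 9. The C6 carbinol is the single stereocentre that the route must create with a chiral reagent. The gain is an achiral aldehyde and a commercial alkyne. The demand is an enantioselective ynone reduction that does not enolise the skipped C7 position.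

8 goes back through 7 and 6 to 5, which is cut at C9–C11 and C8–C17 into 1, 2 and a methyl group from trimethylaluminium. The gain is three commercial compounds. The demand is a syn carbometalation that fixes the (E)-C8=C9 alkene and an alkenyl–epoxide coupling with retention.

## Other disconnections considered

Alternative 1: The cut is made at O9–C13 and O16–C15. In the forward step the epoxy diol acetal A2 (9-hydroxyl, 13,14-epoxide, C16 hydroxyl, C15 dimethyl acetal) is treated with acid: the 9-hydroxyl opens the epoxide at C13 with inversion and the C16 hydroxyl closes onto C15, giving the bis-spiro ether A1. In its favour, C13 comes stereospecifically from a reagent-controlled epoxide and both ether rings form in one flask. Against it, A1 still carries a C14 hydroxyl and a C15 methoxy group, and converting that pair into the C14=C15 enol ether needs a reductive 1,2-elimination of two or three steps next to an acid-labile spiro ether. The plan also presupposes a decalin lactone with the 9α-hydroxyl and 8α-methyl in place, so it competes with steps 28–33 and not with the ring construction. On mechanism its first event is the same as in step 29, so the two are equal in control of C13. A1 is the better plan in closing the second ring in the same operation. The chosen endgame is the better one in reaching the enol ether from a C14 ketone under basic conditions. The step counts of the two endgames are about equal.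

Alternative 2: The cut is made at C4–C5 and C10–C20. Irradiation of the enone ester A4 should give the cyclobutane lactone A3, and a later retro-aldol would release C20 as a formyl group on C10. In its favour, the lactone is present from the start with the correct C6 configuration, both quaternary carbons form in one step, C20 arrives already oxidised and no C3 ketone has to be deleted. The C9 ketone of A3 would also accept the side chain as a nucleophile and give the 9α-oxygen directly. On these points it is better than the chosen plan, which needs a C6 inversion, a three-step deoxygenation and four steps to oxygenate C9. Against it, the key step closes only a temporary four-membered ring and the lactone; ring A must be closed later by C3–C4 alkylation, where C4 is set a second time, and the C8 methyl still has to be introduced. On structure, A3 holds one carbocycle of the decalin and three of its stereocentres, whereas step 15 gives two rings and four stereocentres. On mechanism, a triplet cycloaddition with diradical intermediates replaces a ground-state cascade through chair transition states. Overall step economy should be similar.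

Alternative 3: The cut is made at the O–C9 bond. Base should make the C13 alkoxide of the enone carbinol A6 add 5-exo-trig to C9, and protonation would then set C8 in the 7-oxo spiro ether A5. In its favour, C13 is preset in a small building block, and the C9–O bond and the C8 configuration are set together, with the methyl equilibrating to the equatorial position next to the ketone. On C8 and C9 this is better than steps 19–23 of the chosen plan, and on C13 it is its equal with fewer steps. Against it, a hindered tertiary alkoxide must add to a fully substituted carbon beside quaternary C10, and this reversible addition may rest on the side of A6. A5 also has a C7 ketone that the target lacks and no oxygen at C6, so C6 must be oxidised, C7 deoxygenated and the methyl ester lactonised late, beside the spiro ether and the alkyne. The decalin of A6 still needs its own ring-forming step. Overall it is stronger at the spiro centre, weaker in the lactone region, and at best equal in step count.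

Key step: step 15

Remark on the chemistry: the cyclization substrate 23 has two C=C bonds and is named as a (6Z,10E)-dienyl β-keto ester (the C5=C10 alkene has the farnesyl-type geometry, C1 trans to C6, but is Z by the sequence rule because C20 is oxygenated); C20 is carried as the acetate of the target; labdane numbering is used for 24–53, and C4 of 21–23 is an inconsequential epimeric mixture.

Step 1
Reactants: 1 tert-butyl(but-3-yn-1-yloxy)dimethylsilane; 2 oxirane
Product: 5 (E)-6-(tert-butyldimethylsilyloxy)-4-methylhex-3-en-1-ol, via alkenyldimethylalane 3 (not isolated), via lithium alkenylaluminate 4 (not isolated)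
Conditions: Me3Al, Cp2ZrCl2 (cat.), CH2Cl2, 0 °C to rt; n-BuLi, hexane–THF, −78 °C; 2, −78 to 0 °C; H2O
Reagents that add atoms: trimethylaluminium C[Al](C)C
Why: Zirconium-catalysed Negishi carboalumination adds CH3 and Al syn across the terminal alkyne with the metal on the terminal carbon, which fixes the (E)-C8=C9 geometry; the lithium alanate then opens oxirane with retention at the alkenyl carbon.

Step 2
Reactants: 5 (E)-6-(tert-butyldimethylsilyloxy)-4-methylhex-3-en-1-ol
Product: 6 (E)-1-(tert-butyldimethylsilyloxy)-6-(tert-butyldiphenylsilyloxy)-3-methylhex-3-ene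
Conditions: TBDPSCl, imidazole, DMF, rt
Reagents that add atoms: tert-butyl(chloro)diphenylsilane CC(C)(C)[Si](Cl)(c1ccccc1)c1ccccc1
Why: Imidazole-promoted silylation of the primary alcohol; no stereo element is touched.

Step 3
Reactants: 6 (E)-1-(tert-butyldimethylsilyloxy)-6-(tert-butyldiphenylsilyloxy)-3-methylhex-3-ene
Product: 7 (E)-6-(tert-butyldiphenylsilyloxy)-3-methylhex-3-en-1-ol
Conditions: PPTS (cat.), EtOH, 40 °C
Reagents that add atoms: none
Why: Acid-catalysed solvolysis removes the primary tert-butyldimethylsilyl ether much faster than the bulkier, more acid-stable tert-butyldiphenylsilyl ether.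

Step 4
Reactants: 7 (E)-6-(tert-butyldiphenylsilyloxy)-3-methylhex-3-en-1-ol
Product: 8 (E)-6-(tert-butyldiphenylsilyloxy)-3-methylhex-3-enal
Conditions: Dess–Martin periodinane, NaHCO3, CH2Cl2, 0 °C; used crude
Reagents that add atoms: none
Why: Dess–Martin oxidation under bicarbonate buffer should give the β,γ-unsaturated aldehyde without moving the alkene into conjugation.

Step 5
Reactants: 8 (E)-6-(tert-butyldiphenylsilyloxy)-3-methylhex-3-enal; 9 tert-butyldimethyl(prop-2-yn-1-yloxy)silane
Product: 11 rac-(E)-1-(tert-butyldimethylsilyloxy)-9-(tert-butyldiphenylsilyloxy)-6-methylnon-6-en-2-yn-4-ol, via lithium acetylide 10 (not isolated)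
Conditions: 9, n-BuLi, THF, −78 °C; then 8, −78 °C; H2O
Reagents that add atoms: none
Why: 1,2-Addition of a lithium acetylide to the aldehyde at −78 °C outruns enolisation; the carbinol is made racemic on purpose because steps 6 and 7 set C6.

Step 6
Reactants: 11 rac-(E)-1-(tert-butyldimethylsilyloxy)-9-(tert-butyldiphenylsilyloxy)-6-methylnon-6-en-2-yn-4-ol
Product: 12 (E)-1-(tert-butyldimethylsilyloxy)-9-(tert-butyldiphenylsilyloxy)-6-methylnon-6-en-2-yn-4-one
Conditions: Dess–Martin periodinane, NaHCO3, CH2Cl2, 0 °C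
Reagents that add atoms: none
Why: Dess–Martin oxidation of a propargylic alcohol to the ynone under buffered conditions that should leave the skipped C8=C9 alkene in place.

Step 7
Reactants: 12 (E)-1-(tert-butyldimethylsilyloxy)-9-(tert-butyldiphenylsilyloxy)-6-methylnon-6-en-2-yn-4-one
Product: 13 (4S,6E)-1-(tert-butyldimethylsilyloxy)-9-(tert-butyldiphenylsilyloxy)-6-methylnon-6-en-2-yn-4-ol
Conditions: Ru[(S,S)-TsDPEN](p-cymene) (2 mol%, 16-electron amido complex), i-PrOH, rt
Reagents that add atoms: none
Why: Noyori asymmetric transfer hydrogenation of an α,β-acetylenic ketone: the (S,S)-catalyst distinguishes the alkynyl from the alkyl arm and should give the (S)-propargylic alcohol (C6); the base-free complex avoids enolisation toward C7.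

Step 8
Reactants: 13 (4S,6E)-1-(tert-butyldimethylsilyloxy)-9-(tert-butyldiphenylsilyloxy)-6-methylnon-6-en-2-yn-4-ol
Product: 15 (2Z,4S,6E)-1-(tert-butyldimethylsilyloxy)-9-(tert-butyldiphenylsilyloxy)-2-iodo-6-methylnona-2,6-dien-4-ol, via cyclic alkenylalanate 14 (not isolated)
Conditions: NaAlH2(OCH2CH2OMe)2, THF, 0 °C to rt; I2, THF, −78 °C
Reagents that add atoms: iodine II
Why: Alkoxide-directed trans-hydroalumination of the propargylic alcohol puts H on C5 and Al on C10 in a five-membered alanate; iodinolysis with retention gives the vinyl iodide with iodine cis to C6, the site that becomes C20.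

Step 9
Reactants: 15 (2Z,4S,6E)-1-(tert-butyldimethylsilyloxy)-9-(tert-butyldiphenylsilyloxy)-2-iodo-6-methylnona-2,6-dien-4-ol
Product: 16 (2Z,4S,6E)-1,4-bis(tert-butyldimethylsilyloxy)-9-(tert-butyldiphenylsilyloxy)-2-iodo-6-methylnona-2,6-diene
Conditions: TBSOTf, 2,6-lutidine, CH2Cl2, −78 to 0 °C
Reagents that add atoms: tert-butyldimethylsilyl trifluoromethanesulfonate CC(C)(C)[Si](C)(C)OS(=O)(=O)C(F)(F)F
Why: Silylation of the secondary allylic alcohol with the silyl triflate installs the bulky C6 group that steers the key step.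

Step 10
Reactants: 16 (2Z,4S,6E)-1,4-bis(tert-butyldimethylsilyloxy)-9-(tert-butyldiphenylsilyloxy)-2-iodo-6-methylnona-2,6-diene
Product: 17 (2Z,4S,6E)-4-(tert-butyldimethylsilyloxy)-9-(tert-butyldiphenylsilyloxy)-2-iodo-6-methylnona-2,6-dien-1-ol
Conditions: HF·pyridine, pyridine, THF, 0 °C
Reagents that add atoms: none
Why: Buffered HF·pyridine cleaves the unhindered primary allylic silyl ether selectively over the secondary tert-butyldimethylsilyl and the tert-butyldiphenylsilyl ethers.

Step 11
Reactants: 17 (2Z,4S,6E)-4-(tert-butyldimethylsilyloxy)-9-(tert-butyldiphenylsilyloxy)-2-iodo-6-methylnona-2,6-dien-1-ol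
Product: 18 (2Z,4S,6E)-1-bromo-4-(tert-butyldimethylsilyloxy)-9-(tert-butyldiphenylsilyloxy)-2-iodo-6-methylnona-2,6-diene
Conditions: CBr4, PPh3, 2,6-lutidine, CH2Cl2, 0 °C
Reagents that add atoms: carbon tetrabromide BrC(Br)(Br)Br
Why: Appel bromination of the primary allylic alcohol (SN2 at C1, no allylic transposition); lutidine shields the silyl ethers from acid.

Step 12
Reactants: 18 (2Z,4S,6E)-1-bromo-4-(tert-butyldimethylsilyloxy)-9-(tert-butyldiphenylsilyloxy)-2-iodo-6-methylnona-2,6-diene; 19 methyl 2-methyl-3-oxobutanoate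
Product: 21 methyl (6Z,8S,10E)-8-(tert-butyldimethylsilyloxy)-13-(tert-butyldiphenylsilyloxy)-6-iodo-2,10-dimethyl-3-oxotrideca-6,10-dienoate, via acetoacetate dianion 20 (not isolated)
Conditions: 19, NaH, THF, 0 °C; n-BuLi, 0 °C; 18, −78 to 0 °C; H2O
Reagents that add atoms: none
Why: γ-Alkylation of the acetoacetate dianion: the terminal carbanion is far more nucleophilic than the stabilised enolate and displaces the allylic bromide (C1–C2 bond) at low temperature, while the vinyl iodide is inert.

Step 13
Reactants: 21 methyl (6Z,8S,10E)-8-(tert-butyldimethylsilyloxy)-13-(tert-butyldiphenylsilyloxy)-6-iodo-2,10-dimethyl-3-oxotrideca-6,10-dienoate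
Product: 22 methyl (6Z,8S,10E)-8-(tert-butyldimethylsilyloxy)-13-(tert-butyldiphenylsilyloxy)-6-(hydroxymethyl)-2,10-dimethyl-3-oxotrideca-6,10-dienoate
Conditions: Bu3SnCH2OH, Pd(PPh3)4 (5 mol%), toluene, 90 °C
Reagents that add atoms: (tributylstannyl)methanol OC[Sn](CCCC)(CCCC)CCCC
Why: Stille coupling transfers the hydroxymethyl group to C10 with retention of alkene geometry, so C20 ends cis to C6 and C1 trans to it.

Step 14
Reactants: 22 methyl (6Z,8S,10E)-8-(tert-butyldimethylsilyloxy)-13-(tert-butyldiphenylsilyloxy)-6-(hydroxymethyl)-2,10-dimethyl-3-oxotrideca-6,10-dienoate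
Product: 23 methyl (6Z,8S,10E)-6-(acetoxymethyl)-8-(tert-butyldimethylsilyloxy)-13-(tert-butyldiphenylsilyloxy)-2,10-dimethyl-3-oxotrideca-6,10-dienoate
Conditions: Ac2O, pyridine, CH2Cl2, 0 °C
Reagents that add atoms: acetic anhydride CC(=O)OC(C)=O
Why: Pyridine-mediated acetylation of the primary allylic alcohol; the acetate is introduced only after the dianion step, so it never meets a strong base or a neighbouring free hydroxyl that could take it over.

Step 15
Reactants: 23 methyl (6Z,8S,10E)-6-(acetoxymethyl)-8-(tert-butyldimethylsilyloxy)-13-(tert-butyldiphenylsilyloxy)-2,10-dimethyl-3-oxotrideca-6,10-dienoate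
Product: 24 methyl 20-acetoxy-6α-(tert-butyldimethylsilyloxy)-12-(tert-butyldiphenylsilyloxy)-3-oxo-13,14,15,16-tetranorlabd-8(17)-en-19-oate
Conditions: Mn(OAc)3·2H2O (2.2 equiv), Cu(OAc)2·H2O (1 equiv), degassed AcOH, rt
Reagents that add atoms: none
Why: Mn(OAc)3 forms the manganese enolate of the β-keto ester and oxidises it to the electrophilic tertiary C4 radical, the known oxidative free-radical polyene cyclization of unsaturated α-substituted β-keto esters with trivalent manganese and divalent copper. Ring A closes by 6-endo-trig addition of C4 to C5 and ring B by 6-endo-trig addition of the tertiary C10 radical to C9, each through a chair-like transition state; Cu(OAc)2 then oxidises the tertiary C8 radical and the alkylcopper intermediate loses a C17 hydrogen to give the exocyclic alkene. C4 is set by the chair of ring A, in which the ketone stays in the ring and the ester takes the axial site cis to C20. The trans ring fusion at C5 and C10 follows from the geometry of the C5=C10 alkene (C1 trans to C6), and the equatorial C11 chain at C9 from the (E)-C8=C9 alkene. The absolute sense of all four centres is relayed from C6: its silyloxy group takes the equatorial site of the ring B chair with the C6–H bond eclipsing the C20 arm (least allylic 1,3-strain), so only one face of the C5=C10 alkene is open to C4. The step needs 6-endo over 5-exo closure at both alkenes, secured by the 1,1-disubstituted carbons C10 and C8 that give tertiary radicals, and termination by elimination instead of hydrogen abstraction, secured by the copper salt. The acetate and both silyl ethers should be inert to the oxidant in acetic acid at room temperature.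

Step 16
Reactants: 24 methyl 20-acetoxy-6α-(tert-butyldimethylsilyloxy)-12-(tert-butyldiphenylsilyloxy)-3-oxo-13,14,15,16-tetranorlabd-8(17)-en-19-oate
Product: 25 methyl 20-acetoxy-3β-hydroxy-6α-(tert-butyldimethylsilyloxy)-12-(tert-butyldiphenylsilyloxy)-13,14,15,16-tetranorlabd-8(17)-en-19-oate
Conditions: NaBH4, THF–MeOH, −20 °C
Reagents that add atoms: none
Why: Borohydride reduction of the hindered C3 ketone (axial attack, 3β-alcohol expected) leaves both esters alone; the new centre is removed in step 18.

Step 17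
Reactants: 25 methyl 20-acetoxy-3β-hydroxy-6α-(tert-butyldimethylsilyloxy)-12-(tert-butyldiphenylsilyloxy)-13,14,15,16-tetranorlabd-8(17)-en-19-oate
Product: 26 methyl 20-acetoxy-3β-(imidazol-1-ylthiocarbonyloxy)-6α-(tert-butyldimethylsilyloxy)-12-(tert-butyldiphenylsilyloxy)-13,14,15,16-tetranorlabd-8(17)-en-19-oate
Conditions: 1,1′-thiocarbonyldiimidazole, DMAP, ClCH2CH2Cl, 70 °C
Reagents that add atoms: 1,1′-thiocarbonyldiimidazole S=C(n1ccnc1)n1ccnc1
Why: Thioacylation of the secondary alcohol under neutral conditions (first half of the Barton–McCombie deoxygenation) avoids the retro-aldol cleavage that an alkoxide of this β-hydroxy ester could undergo.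

Step 18
Reactants: 26 methyl 20-acetoxy-3β-(imidazol-1-ylthiocarbonyloxy)-6α-(tert-butyldimethylsilyloxy)-12-(tert-butyldiphenylsilyloxy)-13,14,15,16-tetranorlabd-8(17)-en-19-oate
Product: 27 methyl 20-acetoxy-6α-(tert-butyldimethylsilyloxy)-12-(tert-butyldiphenylsilyloxy)-13,14,15,16-tetranorlabd-8(17)-en-19-oate
Conditions: Bu3SnH, AIBN, toluene, 100 °C
Reagents that add atoms: none
Why: Barton–McCombie radical deoxygenation: the stannyl radical adds to C=S, the C3–O bond fragments and the secondary radical takes hydrogen from Bu3SnH; the 8(17)-alkene is too far away to trap it.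

Step 19
Reactants: 27 methyl 20-acetoxy-6α-(tert-butyldimethylsilyloxy)-12-(tert-butyldiphenylsilyloxy)-13,14,15,16-tetranorlabd-8(17)-en-19-oate
Product: 28 methyl 20-acetoxy-8-oxo-6α-(tert-butyldimethylsilyloxy)-12-(tert-butyldiphenylsilyloxy)-13,14,15,16,17-pentanorlabdan-19-oate
Conditions: O3, CH2Cl2–MeOH, −78 °C; Me2S
Reagents that add atoms: ozone [O-][O+]=O
Why: Ozonolysis of the only alkene with reductive work-up gives the C8 ketone.

Step 20
Reactants: 28 methyl 20-acetoxy-8-oxo-6α-(tert-butyldimethylsilyloxy)-12-(tert-butyldiphenylsilyloxy)-13,14,15,16,17-pentanorlabdan-19-oate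
Product: 29 methyl 20-acetoxy-8-(trimethylsilyloxy)-6α-(tert-butyldimethylsilyloxy)-12-(tert-butyldiphenylsilyloxy)-13,14,15,16,17-pentanorlabd-8-en-19-oate
Conditions: TMSCl, NaI, Et3N, MeCN, rt
Reagents that add atoms: chlorotrimethylsilane C[Si](C)(C)Cl
Why: Silyl enol ether formation with iodotrimethylsilane made in situ and triethylamine is equilibrating and should favour the more substituted C8=C9 isomer; no strong base is present, so the β-silyloxy group at C6 is not eliminated.

Step 21
Reactants: 29 methyl 20-acetoxy-8-(trimethylsilyloxy)-6α-(tert-butyldimethylsilyloxy)-12-(tert-butyldiphenylsilyloxy)-13,14,15,16,17-pentanorlabd-8-en-19-oate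
Product: 32 methyl 20-acetoxy-9α-hydroxy-8-oxo-6α-(tert-butyldimethylsilyloxy)-12-(tert-butyldiphenylsilyloxy)-13,14,15,16,17-pentanorlabdan-19-oate, via silyloxy epoxide 30 (not isolated), via 9-silyloxy ketone 31 (not isolated)
Conditions: mCPBA, NaHCO3, CH2Cl2, −20 to 0 °C; then 1 M HCl, THF, 0 °C
Reagents that add atoms: 3-chloroperoxybenzoic acid OOC(=O)c1cccc(Cl)c1
Why: Rubottom oxidation: the peracid epoxidises the enol ether from the α face, anti to the axial C20 arm, and silyl migration with ring opening leaves the oxygen 9α and C11 β; brief dilute acid frees the tertiary alcohol.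

Step 22
Reactants: 32 methyl 20-acetoxy-9α-hydroxy-8-oxo-6α-(tert-butyldimethylsilyloxy)-12-(tert-butyldiphenylsilyloxy)-13,14,15,16,17-pentanorlabdan-19-oate
Product: 33 methyl 20-acetoxy-9α-hydroxy-6α-(tert-butyldimethylsilyloxy)-12-(tert-butyldiphenylsilyloxy)-13,14,15,16-tetranorlabd-8(17)-en-19-oate
Conditions: Zn, CH2Br2, TiCl4, THF–CH2Cl2, 0 °C to rt
Reagents that add atoms: dibromomethane BrCBr
Why: Lombardo–Takai methylenation converts the hindered, enolisable ketone to the methylene compound and, unlike a phosphorus ylide, does not attack the acetate.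

Step 23
Reactants: 33 methyl 20-acetoxy-9α-hydroxy-6α-(tert-butyldimethylsilyloxy)-12-(tert-butyldiphenylsilyloxy)-13,14,15,16-tetranorlabd-8(17)-en-19-oate
Product: 34 methyl 20-acetoxy-9α-hydroxy-6α-(tert-butyldimethylsilyloxy)-12-(tert-butyldiphenylsilyloxy)-13,14,15,16-tetranorlabdan-19-oate (8α-methyl)
Conditions: Mn(dpm)3 (10 mol%), PhSiH3, t-BuOOH, i-PrOH, rt
Reagents that add atoms: none
Why: Manganese hydride hydrogen-atom-transfer hydrogenation: H adds to C17 and the tertiary C8 radical is then quenched along the axial β direction, so the methyl should settle equatorial (8α), the thermodynamically preferred epimer; surface hydrogenation from the open α face would give the other.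

Step 24
Reactants: 34 methyl 20-acetoxy-9α-hydroxy-6α-(tert-butyldimethylsilyloxy)-12-(tert-butyldiphenylsilyloxy)-13,14,15,16-tetranorlabdan-19-oate (8α-methyl)
Product: 35 methyl 20-acetoxy-6α,9α,12-trihydroxy-13,14,15,16-tetranorlabdan-19-oate
Conditions: Bu4NF, AcOH, THF, rt
Reagents that add atoms: none
Why: Fluoride cleaves both silyl ethers; the acetic acid buffer keeps the acetate in place, and the 6α-hydroxyl, trans to C19, cannot lactonise.

Step 25
Reactants: 35 methyl 20-acetoxy-6α,9α,12-trihydroxy-13,14,15,16-tetranorlabdan-19-oate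
Product: 37 20-acetoxy-9α-hydroxy-12-iodo-13,14,15,16-tetranorlabdan-19,6β-olide, via bis-mesylate 36 (not isolated)
Conditions: Ms2O, pyridine, CH2Cl2, 0 °C; then NaI, DMF, 90 °C
Reagents that add atoms: sodium iodide [Na+].[I-]
Why: The primary and secondary alcohols are mesylated while the tertiary 9-hydroxyl is inert. On heating with iodide the C12 mesylate undergoes Finkelstein exchange, and the axial ester carbonyl displaces the equatorial C6 mesylate from the β face (intramolecular SN2, inversion at C6). Iodide then demethylates the methoxy-oxocarbenium ion to the 19,6β-lactone.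

Step 26
Reactants: 38 but-2-yne-1,4-diol
Product: 40 (Z)-2-iodobut-2-ene-1,4-diol, via cyclic alkenylalanate 39 (not isolated)
Conditions: NaAlH2(OCH2CH2OMe)2, THF, 0 °C to rt; I2, THF, −78 °C
Reagents that add atoms: iodine II
Why: Alkoxide-directed trans-hydroalumination and iodinolysis give the (Z)-iodide in which the two hydroxymethyl groups are trans to each other.

Step 27
Reactants: 40 (Z)-2-iodobut-2-ene-1,4-diol
Product: 41 (Z)-2-iodo-1,4-bis(triethylsilyloxy)but-2-ene
Conditions: TESCl, imidazole, DMF, 0 °C to rt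
Reagents that add atoms: chlorotriethylsilane CC[Si](Cl)(CC)CC
Why: Silylation of both primary alcohols as acid-labile triethylsilyl ethers.

Step 28
Reactants: 37 20-acetoxy-9α-hydroxy-12-iodo-13,14,15,16-tetranorlabdan-19,6β-olide; 41 (Z)-2-iodo-1,4-bis(triethylsilyloxy)but-2-ene
Product: 45 (13E)-20-acetoxy-9α,15,16-trihydroxylabd-13-en-19,6β-olide, via alkenyllithium 42 (not isolated), via alkenylzinc chloride 43 (not isolated), via bis-triethylsilyl ether 44 (not isolated)
Conditions: 41 (3 equiv), t-BuLi, Et2O, −78 °C; ZnCl2, THF, −78 °C to rt; 37, Pd2(dba)3 (2 mol%), P(c-C5H9)3 (8 mol%), N-methylimidazole, THF–NMP, 80 °C; then 1 M HCl, THF, rt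
Reagents that add atoms: none
Why: Negishi coupling of a primary alkyl iodide with an alkenylzinc halide under a bulky trialkylphosphine–palladium catalyst, which suppresses β-hydride elimination. The alkenyl geometry is retained (C12 cis to C15), and the alkenylzinc is used in excess to absorb the free 9-hydroxyl. Acidic work-up removes the triethylsilyl groups.

Step 29
Reactants: 45 (13E)-20-acetoxy-9α,15,16-trihydroxylabd-13-en-19,6β-olide
Product: 47 (13S,14R)-20-acetoxy-9α,13-epoxy-14,15,16-trihydroxylabdan-19,6β-olide, via epoxy diol 46 (not isolated)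
Conditions: Ti(Oi-Pr)4, D-(−)-diethyl tartrate, t-BuOOH, 4 Å MS, CH2Cl2, −20 °C; then CSA (cat.), 0 °C
Reagents that add atoms: tert-butyl hydroperoxide CC(C)(C)OO
Why: Sharpless asymmetric epoxidation: D-(−)-tartrate should deliver oxygen to the face of the C13=C14 alkene that gives the (13R,14R)-epoxide; the two allylic hydroxyls are trans and direct to the same face. The 9α-hydroxyl then opens the epoxide 5-exo at the tertiary C13 with inversion, which sets C13 as in the target.

Step 30
Reactants: 47 (13S,14R)-20-acetoxy-9α,13-epoxy-14,15,16-trihydroxylabdan-19,6β-olide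
Product: 49 (13S,14R)-20-acetoxy-9α,13:15,16-diepoxy-14-hydroxylabdan-19,6β-olide, via primary tosylate 48 (not isolated)
Conditions: TsCl (1.1 equiv), pyridine, 0 to 40 °C
Reagents that add atoms: none
Why: Sulfonylation of one primary hydroxyl of the 1,4-diol is followed by 5-exo-tet displacement by the other (Williamson-type cyclodehydration, helped by the quaternary C13). Either primary tosylate leads to the same oxolane, and the secondary C14 alcohol reacts more slowly.

Step 31
Reactants: 49 (13S,14R)-20-acetoxy-9α,13:15,16-diepoxy-14-hydroxylabdan-19,6β-olide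
Product: 50 (13S)-20-acetoxy-9α,13:15,16-diepoxy-14-oxolabdan-19,6β-olide
Conditions: Dess–Martin periodinane, NaHCO3, CH2Cl2, rt
Reagents that add atoms: none
Why: Dess–Martin oxidation of the secondary alcohol to the oxolan-3-one; C13 is quaternary and cannot epimerise.

Step 32
Reactants: 50 (13S)-20-acetoxy-9α,13:15,16-diepoxy-14-oxolabdan-19,6β-olide
Product: 52 (13S)-20-acetoxy-9α,13:15,16-diepoxy-14-(trifluoromethylsulfonyloxy)labd-14-en-19,6β-olide, via potassium enolate 51 (not isolated)
Conditions: KN(SiMe3)2 (1.05 equiv), THF, −78 °C; PhNTf2, −78 to 0 °C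
Reagents that add atoms: N-phenylbis(trifluoromethanesulfonimide) O=S(=O)(N(c1ccccc1)S(=O)(=O)C(F)(F)F)C(F)(F)F
Why: Enolisation can occur only at C15 (C13 is quaternary, and the ketone α-CH2 is far more acidic than the acetate); O-sulfonylation of the enolate gives the enol triflate that holds the C14=C15 double bond.

Step 33
Reactants: 52 (13S)-20-acetoxy-9α,13:15,16-diepoxy-14-(trifluoromethylsulfonyloxy)labd-14-en-19,6β-olide
Product: 53 (13R)-20-acetoxy-9α,13:15,16-diepoxylabd-14-en-19,6β-olide (CNP0218619.1)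
Conditions: Pd(OAc)2 (5 mol%), PPh3, Bu3N (3 equiv), HCO2H (2 equiv), DMF, 60 °C
Reagents that add atoms: none
Why: Palladium-catalysed formate reduction of the enol triflate (oxidative addition to zerovalent palladium, formate exchange, decarboxylation, reductive elimination) replaces the triflate by hydrogen. The acid-labile enol ether is thus revealed last, in a medium kept basic by excess amine.

Compound list

1 | tert-butyl(but-3-yn-1-yloxy)dimethylsilane | C#CCCO[Si](C)(C)C(C)(C)C | starting material
2 | oxirane (ethylene oxide) | C1CO1 | starting material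
3 | [(E)-4-(tert-butyldimethylsilyloxy)-2-methylbut-1-enyl]dimethylalane | C[Al](C)/C=C(\C)CCO[Si](C)(C)C(C)(C)C | intermediate
4 | lithium butyl[(E)-4-(tert-butyldimethylsilyloxy)-2-methylbut-1-enyl]dimethylaluminate | [Li+].CCCC[Al-](C)(C)/C=C(\C)CCO[Si](C)(C)C(C)(C)C | intermediate
5 | (E)-6-(tert-butyldimethylsilyloxy)-4-methylhex-3-en-1-ol | OCC/C=C(\C)CCO[Si](C)(C)C(C)(C)C | intermediate
6 | (E)-1-(tert-butyldimethylsilyloxy)-6-(tert-butyldiphenylsilyloxy)-3-methylhex-3-ene | CC(C)(C)[Si](OCC/C=C(\C)CCO[Si](C)(C)C(C)(C)C)(c1ccccc1)c1ccccc1 | intermediate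
7 | (E)-6-(tert-butyldiphenylsilyloxy)-3-methylhex-3-en-1-ol | OCC/C(C)=C/CCO[Si](c1ccccc1)(c1ccccc1)C(C)(C)C | intermediate
8 | (E)-6-(tert-butyldiphenylsilyloxy)-3-methylhex-3-enal | O=CC/C(C)=C/CCO[Si](c1ccccc1)(c1ccccc1)C(C)(C)C | intermediate
9 | tert-butyldimethyl(prop-2-yn-1-yloxy)silane | C#CCO[Si](C)(C)C(C)(C)C | starting material
10 | lithium 3-(tert-butyldimethylsilyloxy)prop-1-yn-1-ide | [Li]C#CCO[Si](C)(C)C(C)(C)C | intermediate
11 | rac-(E)-1-(tert-butyldimethylsilyloxy)-9-(tert-butyldiphenylsilyloxy)-6-methylnon-6-en-2-yn-4-ol | CC(C)(C)[Si](C)(C)OCC#CC(O)C/C(C)=C/CCO[Si](c1ccccc1)(c1ccccc1)C(C)(C)C | intermediate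
12 | (E)-1-(tert-butyldimethylsilyloxy)-9-(tert-butyldiphenylsilyloxy)-6-methylnon-6-en-2-yn-4-one | CC(C)(C)[Si](C)(C)OCC#CC(=O)C/C(C)=C/CCO[Si](c1ccccc1)(c1ccccc1)C(C)(C)C | intermediate
13 | (4S,6E)-1-(tert-butyldimethylsilyloxy)-9-(tert-butyldiphenylsilyloxy)-6-methylnon-6-en-2-yn-4-ol | CC(C)(C)[Si](C)(C)OCC#C[C@@H](O)C/C(C)=C/CCO[Si](c1ccccc1)(c1ccccc1)C(C)(C)C | intermediate
14 | sodium cyclic alkenylalanate of 13 (five-membered O–Al–C10=C5–C6 ring, two 2-methoxyethoxy groups on Al) | [Na+].COCCO[Al-]1(OCCOC)O[C@@H](C/C(C)=C/CCO[Si](c2ccccc2)(c2ccccc2)C(C)(C)C)C=C1CO[Si](C)(C)C(C)(C)C | intermediate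
15 | (2Z,4S,6E)-1-(tert-butyldimethylsilyloxy)-9-(tert-butyldiphenylsilyloxy)-2-iodo-6-methylnona-2,6-dien-4-ol | CC(C)(C)[Si](C)(C)OC/C(I)=C/[C@@H](O)C/C(C)=C/CCO[Si](c1ccccc1)(c1ccccc1)C(C)(C)C | intermediate
16 | (2Z,4S,6E)-1,4-bis(tert-butyldimethylsilyloxy)-9-(tert-butyldiphenylsilyloxy)-2-iodo-6-methylnona-2,6-diene | CC(C)(C)[Si](C)(C)OC/C(I)=C/[C@@H](O[Si](C)(C)C(C)(C)C)C/C(C)=C/CCO[Si](c1ccccc1)(c1ccccc1)C(C)(C)C | intermediate
17 | (2Z,4S,6E)-4-(tert-butyldimethylsilyloxy)-9-(tert-butyldiphenylsilyloxy)-2-iodo-6-methylnona-2,6-dien-1-ol | OC/C(I)=C/[C@@H](O[Si](C)(C)C(C)(C)C)C/C(C)=C/CCO[Si](c1ccccc1)(c1ccccc1)C(C)(C)C | intermediate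
18 | (2Z,4S,6E)-1-bromo-4-(tert-butyldimethylsilyloxy)-9-(tert-butyldiphenylsilyloxy)-2-iodo-6-methylnona-2,6-diene | BrC/C(I)=C/[C@@H](O[Si](C)(C)C(C)(C)C)C/C(C)=C/CCO[Si](c1ccccc1)(c1ccccc1)C(C)(C)C | intermediate
19 | methyl 2-methyl-3-oxobutanoate | COC(=O)C(C)C(C)=O | starting material
20 | sodium lithium dianion of methyl 2-methyl-3-oxobutanoate | [Na+].[Li+].[CH2-]C([O-])=C(C)C(=O)OC | intermediate
21 | methyl (6Z,8S,10E)-8-(tert-butyldimethylsilyloxy)-13-(tert-butyldiphenylsilyloxy)-6-iodo-2,10-dimethyl-3-oxotrideca-6,10-dienoate (C2 epimers) | COC(=O)C(C)C(=O)CC/C(I)=C/[C@@H](O[Si](C)(C)C(C)(C)C)C/C(C)=C/CCO[Si](c1ccccc1)(c1ccccc1)C(C)(C)C | intermediate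
22 | methyl (6Z,8S,10E)-8-(tert-butyldimethylsilyloxy)-13-(tert-butyldiphenylsilyloxy)-6-(hydroxymethyl)-2,10-dimethyl-3-oxotrideca-6,10-dienoate (C2 epimers) | COC(=O)C(C)C(=O)CC/C(CO)=C/[C@@H](O[Si](C)(C)C(C)(C)C)C/C(C)=C/CCO[Si](c1ccccc1)(c1ccccc1)C(C)(C)C | intermediate
23 | methyl (6Z,8S,10E)-6-(acetoxymethyl)-8-(tert-butyldimethylsilyloxy)-13-(tert-butyldiphenylsilyloxy)-2,10-dimethyl-3-oxotrideca-6,10-dienoate (C2 epimers) | COC(=O)C(C)C(=O)CC/C(COC(C)=O)=C/[C@@H](O[Si](C)(C)C(C)(C)C)C/C(C)=C/CCO[Si](c1ccccc1)(c1ccccc1)C(C)(C)C | intermediate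
24 | methyl 20-acetoxy-6α-(tert-butyldimethylsilyloxy)-12-(tert-butyldiphenylsilyloxy)-3-oxo-13,14,15,16-tetranorlabd-8(17)-en-19-oate (4β-CO2Me axial, 5α-H, 9α-H, 10β-CH2OAc) | COC(=O)[C@@]1(C)C(=O)CC[C@]2(COC(C)=O)[C@@H](CCO[Si](c3ccccc3)(c3ccccc3)C(C)(C)C)C(=C)C[C@H](O[Si](C)(C)C(C)(C)C)[C@@H]12 | intermediate
25 | methyl 20-acetoxy-3β-hydroxy-6α-(tert-butyldimethylsilyloxy)-12-(tert-butyldiphenylsilyloxy)-13,14,15,16-tetranorlabd-8(17)-en-19-oate | COC(=O)[C@@]1(C)[C@@H](O)CC[C@]2(COC(C)=O)[C@@H](CCO[Si](c3ccccc3)(c3ccccc3)C(C)(C)C)C(=C)C[C@H](O[Si](C)(C)C(C)(C)C)[C@@H]12 | intermediate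
26 | methyl 20-acetoxy-3β-(imidazol-1-ylthiocarbonyloxy)-6α-(tert-butyldimethylsilyloxy)-12-(tert-butyldiphenylsilyloxy)-13,14,15,16-tetranorlabd-8(17)-en-19-oate | COC(=O)[C@@]1(C)[C@@H](OC(=S)n3ccnc3)CC[C@]2(COC(C)=O)[C@@H](CCO[Si](c3ccccc3)(c3ccccc3)C(C)(C)C)C(=C)C[C@H](O[Si](C)(C)C(C)(C)C)[C@@H]12 | intermediate
27 | methyl 20-acetoxy-6α-(tert-butyldimethylsilyloxy)-12-(tert-butyldiphenylsilyloxy)-13,14,15,16-tetranorlabd-8(17)-en-19-oate | COC(=O)[C@@]1(C)CCC[C@]2(COC(C)=O)[C@@H](CCO[Si](c3ccccc3)(c3ccccc3)C(C)(C)C)C(=C)C[C@H](O[Si](C)(C)C(C)(C)C)[C@@H]12 | intermediate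
28 | methyl 20-acetoxy-8-oxo-6α-(tert-butyldimethylsilyloxy)-12-(tert-butyldiphenylsilyloxy)-13,14,15,16,17-pentanorlabdan-19-oate | COC(=O)[C@@]1(C)CCC[C@]2(COC(C)=O)[C@@H](CCO[Si](c3ccccc3)(c3ccccc3)C(C)(C)C)C(=O)C[C@H](O[Si](C)(C)C(C)(C)C)[C@@H]12 | intermediate
29 | methyl 20-acetoxy-8-(trimethylsilyloxy)-6α-(tert-butyldimethylsilyloxy)-12-(tert-butyldiphenylsilyloxy)-13,14,15,16,17-pentanorlabd-8-en-19-oate | COC(=O)[C@@]1(C)CCC[C@]2(COC(C)=O)C(CCO[Si](c3ccccc3)(c3ccccc3)C(C)(C)C)=C(O[Si](C)(C)C)C[C@H](O[Si](C)(C)C(C)(C)C)[C@@H]12 | intermediate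
30 | 8α,9α-epoxide of 29 (8β-trimethylsilyloxy) | COC(=O)[C@@]1(C)CCC[C@]2(COC(C)=O)[C@]4(CCO[Si](c3ccccc3)(c3ccccc3)C(C)(C)C)O[C@]4(O[Si](C)(C)C)C[C@H](O[Si](C)(C)C(C)(C)C)[C@@H]12 | intermediate
31 | methyl 20-acetoxy-8-oxo-9α-(trimethylsilyloxy)-6α-(tert-butyldimethylsilyloxy)-12-(tert-butyldiphenylsilyloxy)-13,14,15,16,17-pentanorlabdan-19-oate | COC(=O)[C@@]1(C)CCC[C@]2(COC(C)=O)[C@@](O[Si](C)(C)C)(CCO[Si](c3ccccc3)(c3ccccc3)C(C)(C)C)C(=O)C[C@H](O[Si](C)(C)C(C)(C)C)[C@@H]12 | intermediate
32 | methyl 20-acetoxy-9α-hydroxy-8-oxo-6α-(tert-butyldimethylsilyloxy)-12-(tert-butyldiphenylsilyloxy)-13,14,15,16,17-pentanorlabdan-19-oate | COC(=O)[C@@]1(C)CCC[C@]2(COC(C)=O)[C@@](O)(CCO[Si](c3ccccc3)(c3ccccc3)C(C)(C)C)C(=O)C[C@H](O[Si](C)(C)C(C)(C)C)[C@@H]12 | intermediate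
33 | methyl 20-acetoxy-9α-hydroxy-6α-(tert-butyldimethylsilyloxy)-12-(tert-butyldiphenylsilyloxy)-13,14,15,16-tetranorlabd-8(17)-en-19-oate | COC(=O)[C@@]1(C)CCC[C@]2(COC(C)=O)[C@@](O)(CCO[Si](c3ccccc3)(c3ccccc3)C(C)(C)C)C(=C)C[C@H](O[Si](C)(C)C(C)(C)C)[C@@H]12 | intermediate
34 | methyl 20-acetoxy-9α-hydroxy-6α-(tert-butyldimethylsilyloxy)-12-(tert-butyldiphenylsilyloxy)-13,14,15,16-tetranorlabdan-19-oate (8α-methyl, 8β-H) | COC(=O)[C@@]1(C)CCC[C@]2(COC(C)=O)[C@@](O)(CCO[Si](c3ccccc3)(c3ccccc3)C(C)(C)C)[C@H](C)C[C@H](O[Si](C)(C)C(C)(C)C)[C@@H]12 | intermediate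
35 | methyl 20-acetoxy-6α,9α,12-trihydroxy-13,14,15,16-tetranorlabdan-19-oate | COC(=O)[C@@]1(C)CCC[C@]2(COC(C)=O)[C@@](O)(CCO)[C@H](C)C[C@H](O)[C@@H]12 | intermediate
36 | methyl 20-acetoxy-9α-hydroxy-6α,12-bis(methylsulfonyloxy)-13,14,15,16-tetranorlabdan-19-oate | COC(=O)[C@@]1(C)CCC[C@]2(COC(C)=O)[C@@](O)(CCOS(C)(=O)=O)[C@H](C)C[C@H](OS(C)(=O)=O)[C@@H]12 | intermediate
37 | 20-acetoxy-9α-hydroxy-12-iodo-13,14,15,16-tetranorlabdan-19,6β-olide | CC(=O)OC[C@@]12CCC[C@]3(C)C(=O)O[C@H](C[C@@H](C)[C@]1(O)CCI)[C@H]23 | intermediate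
38 | but-2-yne-1,4-diol | OCC#CCO | starting material
39 | disodium cyclic alkenylalanate of but-2-yne-1,4-diol | [Na+].[Na+].COCCO[Al-]1(OCCOC)OCC=C1C[O-] | intermediate
40 | (Z)-2-iodobut-2-ene-1,4-diol | OC/C=C(\I)CO | intermediate
41 | (Z)-2-iodo-1,4-bis(triethylsilyloxy)but-2-ene | CC[Si](CC)(CC)OC/C=C(\I)CO[Si](CC)(CC)CC | intermediate
42 | [(E)-1,4-bis(triethylsilyloxy)but-2-en-2-yl]lithium | CC[Si](CC)(CC)OC/C=C(\[Li])CO[Si](CC)(CC)CC | intermediate
43 | [(Z)-1,4-bis(triethylsilyloxy)but-2-en-2-yl]zinc chloride | CC[Si](CC)(CC)OC/C=C(\[Zn]Cl)CO[Si](CC)(CC)CC | intermediate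
44 | (13E)-20-acetoxy-9α-hydroxy-15,16-bis(triethylsilyloxy)labd-13-en-19,6β-olide | CC(=O)OC[C@@]12CCC[C@]3(C)C(=O)O[C@H](C[C@@H](C)[C@]1(O)CC/C(CO[Si](CC)(CC)CC)=C\CO[Si](CC)(CC)CC)[C@H]23 | intermediate
45 | (13E)-20-acetoxy-9α,15,16-trihydroxylabd-13-en-19,6β-olide | CC(=O)OC[C@@]12CCC[C@]3(C)C(=O)O[C@H](C[C@@H](C)[C@]1(O)CC/C(CO)=C\CO)[C@H]23 | intermediate
46 | (13R,14R)-20-acetoxy-13,14-epoxy-9α,15,16-trihydroxylabdan-19,6β-olide | CC(=O)OC[C@@]12CCC[C@]3(C)C(=O)O[C@H](C[C@@H](C)[C@]1(O)CC[C@]4(CO)O[C@@H]4CO)[C@H]23 | intermediate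
47 | (13S,14R)-20-acetoxy-9α,13-epoxy-14,15,16-trihydroxylabdan-19,6β-olide | CC(=O)OC[C@@]12CCC[C@]3(C)C(=O)O[C@H](C[C@@H](C)[C@]14CC[C@](CO)([C@H](O)CO)O4)[C@H]23 | intermediate
48 | (13S,14R)-20-acetoxy-9α,13-epoxy-14,16-dihydroxy-15-(4-tolylsulfonyloxy)labdan-19,6β-olide | CC(=O)OC[C@@]12CCC[C@]3(C)C(=O)O[C@H](C[C@@H](C)[C@]14CC[C@](CO)([C@H](O)COS(=O)(=O)c5ccc(C)cc5)O4)[C@H]23 | intermediate
49 | (13S,14R)-20-acetoxy-9α,13:15,16-diepoxy-14-hydroxylabdan-19,6β-olide | CC(=O)OC[C@@]12CCC[C@]3(C)C(=O)O[C@H](C[C@@H](C)[C@]14CC[C@]1([C@H](O)COC1)O4)[C@H]23 | intermediate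
50 | (13S)-20-acetoxy-9α,13:15,16-diepoxy-14-oxolabdan-19,6β-olide | CC(=O)OC[C@@]12CCC[C@]3(C)C(=O)O[C@H](C[C@@H](C)[C@]14CC[C@]1(C(=O)COC1)O4)[C@H]23 | intermediate
51 | potassium C14-enolate of 50 (C14=C15) | [K+].CC(=O)OC[C@@]12CCC[C@]3(C)C(=O)O[C@H](C[C@@H](C)[C@]14CC[C@]1(C([O-])=COC1)O4)[C@H]23 | intermediate
52 | (13S)-20-acetoxy-9α,13:15,16-diepoxy-14-(trifluoromethylsulfonyloxy)labd-14-en-19,6β-olide | CC(=O)OC[C@@]12CCC[C@]3(C)C(=O)O[C@H](C[C@@H](C)[C@]14CC[C@]1(C(OS(=O)(=O)C(F)(F)F)=COC1)O4)[C@H]23 | intermediate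
53 | (13R)-20-acetoxy-9α,13:15,16-diepoxylabd-14-en-19,6β-olide (CNP0218619.1) | CC(=O)OC[C@@]12CCC[C@]3(C)C(=O)O[C@H](C[C@@H](C)[C@]14CC[C@]1(C=COC1)O4)[C@H]23 | target

Total step count: 33. Longest linear sequence: 31 steps (steps 1–25 and 28–33); steps 26 and 27 prepare the coupling partner 41.

Steps least certain to work

Step 15 (key step). The cascade may stop after the first ring, the C4 radical may show poor facial discrimination if the C6 silyloxy group does not hold the equatorial site firmly, the C6 silyl ether may be lost slowly in acetic acid, and the copper elimination may give some endocyclic alkene.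

Step 20 (with step 21). Enolisation may go toward C7 instead of C9, which would send the oxygen to C7, and the C6 silyloxy group may be eliminated from the C7 enol. Fallback: the C9 oxygen is introduced without any enol chemistry, setting out from 27. Iodine-catalysed isomerisation in hot benzene should move the exocyclic alkene to the tetrasubstituted position, giving methyl 20-acetoxy-6α-(tert-butyldimethylsilyloxy)-12-(tert-butyldiphenylsilyloxy)-13,14,15,16-tetranorlabd-8-en-19-oate F1. Epoxidation with mCPBA from the α face gives methyl 20-acetoxy-8α,9α-epoxy-6α-(tert-butyldimethylsilyloxy)-12-(tert-butyldiphenylsilyloxy)-13,14,15,16-tetranorlabdan-19-oate F2. Base-free isomerisation of F2 with Al(Oi-Pr)3 in refluxing toluene (proton loss from the C17 methyl) leads to the allylic alcohol 33, where the route is rejoined; steps 19–22 are skipped.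

Step 23. Hydrogen may be delivered to the open α face of the C8 radical, leaving the methyl axial, because the β face carries the axial C20 arm. Fallback: the hydrogen is delivered from the β face by a directing group, setting out from 33. The 9-hydroxyl is masked with TESOTf and 2,6-lutidine as methyl 20-acetoxy-9α-(triethylsilyloxy)-6α-(tert-butyldimethylsilyloxy)-12-(tert-butyldiphenylsilyloxy)-13,14,15,16-tetranorlabd-8(17)-en-19-oate F3. Brief K2CO3 in MeOH at 0 °C removes the acetate to give methyl 20-hydroxy-9α-(triethylsilyloxy)-6α-(tert-butyldimethylsilyloxy)-12-(tert-butyldiphenylsilyloxy)-13,14,15,16-tetranorlabd-8(17)-en-19-oate F4. Hydroxyl-directed hydrogenation (H2, [Ir(cod)(PCy3)(py)]PF6, CH2Cl2) should add hydrogen syn to the β-CH2OH and give methyl 20-hydroxy-9α-(triethylsilyloxy)-6α-(tert-butyldimethylsilyloxy)-12-(tert-butyldiphenylsilyloxy)-13,14,15,16-tetranorlabdan-19-oate F5 with the 8α-methyl. Acetylation (Ac2O, pyridine) gives methyl 20-acetoxy-9α-(triethylsilyloxy)-6α-(tert-butyldimethylsilyloxy)-12-(tert-butyldiphenylsilyloxy)-13,14,15,16-tetranorlabdan-19-oate F6, and the fluoride conditions of step 24 remove all three silyl groups and return to 35. F4 and F5 must be handled without base or heat, because the free C20 hydroxyl could close onto C19.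

Step 28. The alkylpalladium intermediate may undergo β-hydride elimination, the alkenyllithium may lose silyloxide before transmetalation, and the 9-hydroxyl may protonate the zinc reagent. Fallback: the same bond is made by a B-alkyl Suzuki–Miyaura coupling, setting out from 37. Dehydroiodination with DBU in toluene at 90 °C gives 20-acetoxy-9α-hydroxy-13,14,15,16-tetranorlabd-11-en-19,6β-olide F7. Hydroboration with 9-BBN (excess, THF) gives the 12-(9-borabicyclo[3.3.1]nonan-9-yl) derivative of 20-acetoxy-9α-hydroxy-13,14,15,16-tetranorlabdan-19,6β-olide F8. Coupling of F8 with 41 (PdCl2(dppf), K3PO4, DMF–H2O, rt) gives 44, which the acidic work-up of step 28 converts to 45.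

Further compounds

F1 | step 20 | methyl 20-acetoxy-6α-(tert-butyldimethylsilyloxy)-12-(tert-butyldiphenylsilyloxy)-13,14,15,16-tetranorlabd-8-en-19-oate | COC(=O)[C@@]1(C)CCC[C@]2(COC(C)=O)C(CCO[Si](c3ccccc3)(c3ccccc3)C(C)(C)C)=C(C)C[C@H](O[Si](C)(C)C(C)(C)C)[C@@H]12
F2 | step 20 | methyl 20-acetoxy-8α,9α-epoxy-6α-(tert-butyldimethylsilyloxy)-12-(tert-butyldiphenylsilyloxy)-13,14,15,16-tetranorlabdan-19-oate | COC(=O)[C@@]1(C)CCC[C@]2(COC(C)=O)[C@]4(CCO[Si](c3ccccc3)(c3ccccc3)C(C)(C)C)O[C@]4(C)C[C@H](O[Si](C)(C)C(C)(C)C)[C@@H]12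
F3 | step 23 | methyl 20-acetoxy-9α-(triethylsilyloxy)-6α-(tert-butyldimethylsilyloxy)-12-(tert-butyldiphenylsilyloxy)-13,14,15,16-tetranorlabd-8(17)-en-19-oate | COC(=O)[C@@]1(C)CCC[C@]2(COC(C)=O)[C@@](O[Si](CC)(CC)CC)(CCO[Si](c3ccccc3)(c3ccccc3)C(C)(C)C)C(=C)C[C@H](O[Si](C)(C)C(C)(C)C)[C@@H]12
F4 | step 23 | methyl 20-hydroxy-9α-(triethylsilyloxy)-6α-(tert-butyldimethylsilyloxy)-12-(tert-butyldiphenylsilyloxy)-13,14,15,16-tetranorlabd-8(17)-en-19-oate | COC(=O)[C@@]1(C)CCC[C@]2(CO)[C@@](O[Si](CC)(CC)CC)(CCO[Si](c3ccccc3)(c3ccccc3)C(C)(C)C)C(=C)C[C@H](O[Si](C)(C)C(C)(C)C)[C@@H]12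
F5 | step 23 | methyl 20-hydroxy-9α-(triethylsilyloxy)-6α-(tert-butyldimethylsilyloxy)-12-(tert-butyldiphenylsilyloxy)-13,14,15,16-tetranorlabdan-19-oate (8α-methyl) | COC(=O)[C@@]1(C)CCC[C@]2(CO)[C@@](O[Si](CC)(CC)CC)(CCO[Si](c3ccccc3)(c3ccccc3)C(C)(C)C)[C@H](C)C[C@H](O[Si](C)(C)C(C)(C)C)[C@@H]12
F6 | step 23 | methyl 20-acetoxy-9α-(triethylsilyloxy)-6α-(tert-butyldimethylsilyloxy)-12-(tert-butyldiphenylsilyloxy)-13,14,15,16-tetranorlabdan-19-oate (8α-methyl) | COC(=O)[C@@]1(C)CCC[C@]2(COC(C)=O)[C@@](O[Si](CC)(CC)CC)(CCO[Si](c3ccccc3)(c3ccccc3)C(C)(C)C)[C@H](C)C[C@H](O[Si](C)(C)C(C)(C)C)[C@@H]12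
F7 | step 28 | 20-acetoxy-9α-hydroxy-13,14,15,16-tetranorlabd-11-en-19,6β-olide | CC(=O)OC[C@@]12CCC[C@]3(C)C(=O)O[C@H](C[C@@H](C)[C@]1(O)C=C)[C@H]23
F8 | step 28 | 20-acetoxy-12-(9-borabicyclo[3.3.1]nonan-9-yl)-9α-hydroxy-13,14,15,16-tetranorlabdan-19,6β-olide | CC(=O)OC[C@@]12CCC[C@]3(C)C(=O)O[C@H](C[C@@H](C)[C@]1(O)CCB5C6CCCC5CCC6)[C@H]23
A1 | alternative 1 | 20-acetoxy-9α,13:15,16-diepoxy-14-hydroxy-15-methoxylabdan-19,6β-olide | CC(=O)OC[C@@]12CCC[C@]3(C)C(=O)O[C@H](C[C@@H](C)[C@]14CC[C@]1([C@H](O)[C@@H](OC)OC1)O4)[C@H]23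
A2 | alternative 1 | 20-acetoxy-13,14-epoxy-9α,16-dihydroxy-15,15-dimethoxylabdan-19,6β-olide | CC(=O)OC[C@@]12CCC[C@]3(C)C(=O)O[C@H](C[C@@H](C)[C@]1(O)CC[C@]4(CO)O[C@@H]4C(OC)OC)[C@H]23
A3 | alternative 2 | cyclobutane-fused γ-lactone photoadduct with C9 ketone, 3-chloropropyl group on C10 and silyloxy group on C20 | C[C@]12C(=O)O[C@@H]3CCC(=O)[C@](CCCCl)([C@@H]1O[Si](C)(C)C(C)(C)C)[C@H]23
A4 | alternative 2 | 3-(3-chloropropyl)-4-oxocyclohex-2-en-1-yl (E)-3-(tert-butyldimethylsilyloxy)-2-methylprop-2-enoate (carbinol carbon configured as C6 of A3) | O=C1CC[C@@H](OC(=O)/C(C)=C/O[Si](C)(C)C(C)(C)C)C=C1CCCCl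
A5 | alternative 3 | methyl 20-acetoxy-9α,13-epoxy-7-oxo-16-(tert-butyldimethylsilyloxy)-15-(trimethylsilyl)labd-14-yn-19-oate | CC(=O)OC[C@]12CCC[C@](C)(C(=O)OC)[C@@H]1CC(=O)[C@@H](C)[C@]23CC[C@](CO[Si](C)(C)C(C)(C)C)(C#C[Si](C)(C)C)O3
A6 | alternative 3 | methyl 20-acetoxy-13-hydroxy-7-oxo-16-(tert-butyldimethylsilyloxy)-15-(trimethylsilyl)labd-8-en-14-yn-19-oate | CC(=O)OC[C@]12CCC[C@](C)(C(=O)OC)[C@@H]1CC(=O)C(C)=C2CC[C@](O)(CO[Si](C)(C)C(C)(C)C)C#C[Si](C)(C)C
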